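## Retrosynthetic overview

1. Plakortide N (20) ⇐ methyl ester 18 ⇐ C6–C7 bond: axial ipso-alkenylation of the cyclic peroxycarbenium ion from 6-methoxy-1,2-dioxane 9 with (E)-vinylsilane 17 (sets C6, keeps 7E).
2. Key step (step 6): the dioxane ring of 9 is closed through the O2–C3 bond (C–O) by intramolecular SN2 opening of β-lactone 7 by its own C6 methoxy-hydroperoxide (inversion gives 3S cis to the C4 ethyl and unmasks the acid). O1–C6 comes from peroxyketalisation of the ketone of 6.
3. 6 ⇐ ketene + (2S)-2-ethyl-4-oxohexanal 5 (catalytic asymmetric [2+2], sets the C3–O centre) ⇐ ozonolysis ⇐ Rh/BINAP vinyl conjugate addition to (E)-hept-4-en-3-one 3 (sets C4).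
4. 17 ⇐ ethylcupration/iodination/silylation of enyne 13 ⇐ Johnson–Claisen rearrangement of (3R,4E)-hept-4-en-3-ol 10 (sets C10 and 11E) ⇐ CBS reduction of the same enone 3.
5. Ring order: one ring only, the 1,2-dioxane, formed in step 6 before the side chain is attached.

Assumption: the SMILES is read as (3S,4S,6R,7E,10R,11E) with C1 = CO2H, and (E)-hept-4-en-3-one is made in step 1 and not bought.

## Route

Step 1
Reactants: 1 propanal; 2 diethyl (2-oxobutyl)phosphonate
Product: 3 (E)-hept-4-en-3-one
Conditions: LiCl, iPr2NEt, MeCN, rt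
Reagents that add atoms: none
Why: Horner–Wadsworth–Emmons olefination under Masamune–Roush conditions tolerates the enolisable aldehyde and gives the (E)-enone.

Step 2
Reactants: 3 (E)-hept-4-en-3-one
Product: 4 (5S)-5-ethylhept-6-en-3-one
Conditions: CH2=CHBF3K (1.5 equiv), [Rh(cod)2]PF6 (3 mol%), (R)-BINAP (3.3 mol%), toluene/H2O, 105 °C
Reagents that add atoms: potassium vinyltrifluoroborate, [K+].C=C[B-](F)(F)F
Why: Hayashi–Miyaura rhodium/BINAP-catalysed asymmetric 1,4-addition of an alkenylboron reagent, in which the (R)-BINAP–Rh–vinyl complex adds to the same enone face as in aryl additions to (E)-alk-3-en-2-ones, which here corresponds to (S) at the new centre (future C4).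

Step 3
Reactants: 4 (5S)-5-ethylhept-6-en-3-one
Product: 5 (2S)-2-ethyl-4-oxohexanal
Conditions: O3, CH2Cl2, −78 °C; then Me2S, −78 °C → rt
Reagents that add atoms: ozone, [O-][O+]=O
Why: Ozonolysis with reductive work-up cleaves the only C=C to the aldehyde under neutral conditions, so the α-stereocentre is kept if 5 is used at once.

Step 4
Reactants: 5 (2S)-2-ethyl-4-oxohexanal
Product: 6 (4R)-4-[(3S)-5-oxoheptan-3-yl]oxetan-2-one
Conditions: AcCl, iPr2NEt, O-TMS-quinine (10 mol%), LiClO4, CH2Cl2/Et2O, −78 °C
Reagents that add atoms: acetyl chloride, CC(=O)Cl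
Why: Catalytic asymmetric acyl halide–aldehyde cyclocondensation (ketene–aldehyde [2+2] through an alkaloid-bound acetyl ammonium enolate) is aldehyde-selective over the ketone and catalyst-controlled; the quinine-derived catalyst is assigned by analogy to give the (4R) lactone carbon (O-TMS-quinidine gives the epimer), which is the C3–O configuration opposite to the target because step 6 inverts it.

Step 5
Reactants: 6 (4R)-4-[(3S)-5-oxoheptan-3-yl]oxetan-2-one
Product: 7 (4R)-4-[(3S)-5-hydroperoxy-5-methoxyheptan-3-yl]oxetan-2-one (both epimers at the peroxy carbon)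
Conditions: urea–H2O2, Sc(OTf)3 (10 mol%), MeOH, 0 °C → rt
Reagents that add atoms: hydrogen peroxide, OO; methanol, CO
Why: Lewis-acid-catalysed peroxyketalisation of a ketone in methanol (a known route to α-methoxy hydroperoxides) converts only the ketone, and the new centre (future C6) may form as both epimers because it is re-set in step 12.

Step 6
Reactants: 7 (4R)-4-[(3S)-5-hydroperoxy-5-methoxyheptan-3-yl]oxetan-2-one
Product: 9 methyl 2-[(3S,4S)-4,6-diethyl-6-methoxy-1,2-dioxan-3-yl]acetate (both C6 epimers), via caesium carboxylate 8 (not isolated)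
Conditions: Cs2CO3 (1.2 equiv), DMF, 0 °C → rt; then MeI
Reagents that add atoms: iodomethane, IC
Why: Proposed new method: the caesium peroxide anion of the α-methoxy hydroperoxide attacks C3 of the β-lactone in a 6-exo-tet SN2 alkyl–oxygen cleavage (about 23 kcal/mol strain release, carboxylate leaving group, acyl attack would need an eight-membered ring), so the O2–C3 bond forms with inversion (4R lactone carbon becomes 3S, cis to the C4 ethyl) and the carboxylate is unmasked and then methylated; the closest known reactions are SN2 opening of β-lactones at the alkyl carbon by azide, thiolate and carboxylate and intramolecular hydroperoxide displacement of sulfonates, epoxides and oxetanes.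

Step 7
Reactants: 3 (E)-hept-4-en-3-one
Product: 10 (3R,4E)-hept-4-en-3-ol
Conditions: (S)-2-methyl-CBS-oxazaborolidine (10 mol%), catecholborane, toluene, −78 °C; aq. NaOH work-up
Reagents that add atoms: none
Why: Corey–Bakshi–Shibata reduction in which the enone binds with the alkenyl group as the large substituent, so the (S)-catalyst gives the (R)-allylic alcohol, and catecholborane at −78 °C avoids hydroboration and 1,4-reduction.

Step 8
Reactants: 10 (3R,4E)-hept-4-en-3-ol
Product: 11 ethyl (3R,4E)-3-ethylhept-4-enoate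
Conditions: MeC(OEt)3, EtCO2H (cat.), 135 °C, EtOH distilled off
Reagents that add atoms: triethyl orthoacetate, CC(OCC)(OCC)OCC
Why: Johnson–Claisen [3,3] rearrangement through a chair transition state with the carbinol ethyl group equatorial transfers the (3R) C–O centre suprafacially to the new C–C centre (3R, future C10) and gives the (E)-alkene (future 11E).

Step 9
Reactants: 11 ethyl (3R,4E)-3-ethylhept-4-enoate
Product: 13 (4R,5E)-4-ethyloct-5-en-1-yne, via aldehyde 12 (not isolated)
Conditions: iBu2AlH, CH2Cl2, −78 °C; then MeOH, K2CO3, dimethyl (1-diazo-2-oxopropyl)phosphonate, −78 °C → rt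
Reagents that add atoms: dimethyl (1-diazo-2-oxopropyl)phosphonate, CC(=O)C(=[N+]=[N-])P(=O)(OC)OC
Why: Low-temperature iBu2AlH reduction stops at the aluminium hemiacetal, which releases aldehyde 12 on methanolysis, and Seyferth–Gilbert homologation with the Ohira–Bestmann reagent gives the terminal alkyne without touching the β-stereocentre.

Step 10
Reactants: 13 (4R,5E)-4-ethyloct-5-en-1-yne
Product: 15 (1E,4R,5E)-2,4-diethyl-1-iodoocta-1,5-diene, via alkenylcopper 14 (not isolated)
Conditions: EtMgBr, CuBr·SMe2, Et2O/Me2S, −45 → −20 °C; then I2, −40 → 0 °C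
Reagents that add atoms: ethylmagnesium bromide, CC[Mg]Br; iodine, I-I
Why: Normant carbocupration adds ethyl and copper syn across the terminal alkyne (ethyl to the internal carbon), and iodinolysis with retention gives the (1E)-iodide with iodine cis to the new ethyl group, the geometry needed for 7E.

Step 11
Reactants: 15 (1E,4R,5E)-2,4-diethyl-1-iodoocta-1,5-diene
Product: 17 [(1E,4R,5E)-2,4-diethylocta-1,5-dien-1-yl]trimethylsilane, via alkenyllithium 16 (not isolated)
Conditions: t-BuLi (2.1 equiv), Et2O, −78 °C; then Me3SiCl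
Reagents that add atoms: chlorotrimethylsilane, C[Si](C)(C)Cl
Why: Lithium–iodine exchange and silylation of the alkenyllithium both proceed with retention of alkene geometry.

Step 12
Reactants: 9 methyl 2-[(3S,4S)-4,6-diethyl-6-methoxy-1,2-dioxan-3-yl]acetate; 17 [(1E,4R,5E)-2,4-diethylocta-1,5-dien-1-yl]trimethylsilane
Product: 18 methyl 2-[(3S,4S,6R)-6-[(1E,4R,5E)-2,4-diethylocta-1,5-dien-1-yl]-4,6-diethyl-1,2-dioxan-3-yl]acetate
Conditions: 17 (1.5 equiv), Me3SiOTf (1.1 equiv), CH2Cl2, −78 → −40 °C
Reagents that add atoms: none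
Why: Proposed new method: Me3SiOTf ionises the peroxyketal (either C6 epimer) to a cyclic tertiary peroxycarbenium ion, which is attacked by the silicon-bearing carbon of the 2,2-dialkylvinylsilane (tertiary β-silyl cation, then loss of Me3Si+ with retention of the alkene geometry), and attack is axial on the half-chair that keeps the C4 ethyl pseudo-equatorial because the axial face of the other half-chair is blocked by a syn-axial ethyl, so the alkenyl group enters trans to the C4 ethyl and C6 becomes (R); the closest known reactions are Lewis-acid substitutions of peroxyketals by allylsilanes and silyl enol ethers and ipso-substitution of vinylsilanes by oxocarbenium ions.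

Step 13
Reactants: 18 methyl 2-[(3S,4S,6R)-6-[(1E,4R,5E)-2,4-diethylocta-1,5-dien-1-yl]-4,6-diethyl-1,2-dioxan-3-yl]acetate
Product: 20 plakortide N, via lithium carboxylate 19 (not isolated)
Conditions: LiOH, THF/H2O, 0 °C → rt; then 1 M HCl to pH 3
Reagents that add atoms: lithium hydroxide, [Li+].[OH-]
Why: Saponification at 0 °C (hydroxide adds to the ester carbonyl faster than the ester enolises, so no retro-peroxy-Michael ring opening) followed by mild acidification touches no stereocentre.

## Compound list

1 | propanal | CCC=O | starting material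
2 | diethyl (2-oxobutyl)phosphonate | CCC(=O)CP(=O)(OCC)OCC | starting material
3 | (E)-hept-4-en-3-one | CC/C=C/C(=O)CC | intermediate
4 | (5S)-5-ethylhept-6-en-3-one | CCC(=O)C[C@H](CC)C=C | intermediate
5 | (2S)-2-ethyl-4-oxohexanal | CCC(=O)C[C@H](CC)C=O | intermediate
6 | (4R)-4-[(3S)-5-oxoheptan-3-yl]oxetan-2-one | CCC(=O)C[C@H](CC)[C@H]1CC(=O)O1 | intermediate
7 | (4R)-4-[(3S)-5-hydroperoxy-5-methoxyheptan-3-yl]oxetan-2-one (both epimers at the peroxy carbon) | CCC(OC)(OO)C[C@H](CC)[C@H]1CC(=O)O1 | intermediate
8 | caesium 2-[(3S,4S)-4,6-diethyl-6-methoxy-1,2-dioxan-3-yl]acetate (both C6 epimers, not isolated) | CCC1(OC)C[C@H](CC)[C@H](CC(=O)[O-])OO1.[Cs+] | intermediate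
9 | methyl 2-[(3S,4S)-4,6-diethyl-6-methoxy-1,2-dioxan-3-yl]acetate (both C6 epimers) | CCC1(OC)C[C@H](CC)[C@H](CC(=O)OC)OO1 | intermediate
10 | (3R,4E)-hept-4-en-3-ol | CC/C=C/[C@H](O)CC | intermediate
11 | ethyl (3R,4E)-3-ethylhept-4-enoate | CC/C=C/[C@H](CC)CC(=O)OCC | intermediate
12 | (3R,4E)-3-ethylhept-4-enal (not isolated) | CC/C=C/[C@H](CC)CC=O | intermediate
13 | (4R,5E)-4-ethyloct-5-en-1-yne | CC/C=C/[C@H](CC)CC#C | intermediate
14 | [(1E,4R,5E)-2,4-diethylocta-1,5-dien-1-yl]copper, MgBr2 complex (not isolated) | CC/C=C/[C@H](CC)C/C(=C/[Cu])CC | intermediate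
15 | (1E,4R,5E)-2,4-diethyl-1-iodoocta-1,5-diene | CC/C=C/[C@H](CC)C/C(=C/I)CC | intermediate
16 | [(1E,4R,5E)-2,4-diethylocta-1,5-dien-1-yl]lithium (not isolated) | CC/C=C/[C@H](CC)C/C(=C/[Li])CC | intermediate
17 | [(1E,4R,5E)-2,4-diethylocta-1,5-dien-1-yl]trimethylsilane | CC/C=C/[C@H](CC)C/C(=C/[Si](C)(C)C)CC | intermediate
18 | methyl 2-[(3S,4S,6R)-6-[(1E,4R,5E)-2,4-diethylocta-1,5-dien-1-yl]-4,6-diethyl-1,2-dioxan-3-yl]acetate | CC/C=C/[C@H](CC)C/C(=C/[C@@]1(CC)C[C@H](CC)[C@H](CC(=O)OC)OO1)CC | intermediate
19 | lithium 2-[(3S,4S,6R)-6-[(1E,4R,5E)-2,4-diethylocta-1,5-dien-1-yl]-4,6-diethyl-1,2-dioxan-3-yl]acetate (not isolated) | CC/C=C/[C@H](CC)C/C(=C/[C@@]1(CC)C[C@H](CC)[C@H](CC(=O)[O-])OO1)CC.[Li+] | intermediate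
20 | plakortide N, 2-[(3S,4S,6R)-6-[(1E,4R,5E)-2,4-diethylocta-1,5-dien-1-yl]-4,6-diethyl-1,2-dioxan-3-yl]acetic acid | CC/C=C/[C@H](CC)C/C(=C/[C@@]1(CC)C[C@H](CC)[C@H](CC(=O)O)OO1)CC | target

## Step count and risks

Total steps: 13. Longest linear sequence: 8 steps (1, 7, 8, 9, 10, 11, 12, 13; the ring branch 1–6, 12, 13 is equally long).

Three steps most likely to fail:

**Step 6 (new C–O ring closure).** The peroxide anion may be too hindered for SN2 at the branched secondary lactone carbon, or the lactone may be lost to base first. The fallback uses known chemistry, sets out from 5 and returns at 9. Aldehyde-selective Wittig reaction of 5 with Ph3P=CHCO2Me gives methyl (2E,4S)-4-ethyl-6-oxooct-2-enoate F1. Peroxyketalisation of its ketone (urea–H2O2, Sc(OTf)3, MeOH) gives methyl (2E,4S)-4-ethyl-6-hydroperoxy-6-methoxyoct-2-enoate F2. Et2NH in CF3CH2OH then closes the dioxane by the known intramolecular peroxy-Michael addition. This gives 9 together with its C3 epimer (probably the major product), which is removed by chromatography before the route continues from 9.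

**Step 12 (new alkenylation of the peroxycarbenium ion).** The vinylsilane is only a moderate, hindered π-nucleophile, the tertiary peroxycarbenium ion can fragment, and the facial selectivity at C6 is predicted, not measured. The fallback uses known chemistry, sets out from 5 and 15 and returns at 18. The keto enoate F1 (made from 5 as above) is treated at −78 °C with alkenyllithium 16 (from 15 and t-BuLi) after transmetalation with CeCl3. This gives the tertiary allylic alcohol methyl (2E,4S,7E,10R,11E)-4,6,8,10-tetraethyl-6-hydroxytetradeca-2,7,11-trienoate F3 as both C6 epimers. Acid-catalysed perhydrolysis (H2O2, cat. H2SO4, Et2O, 0 °C; SN1 at the tertiary allylic carbon) gives the hydroperoxide methyl (2E,4S,7E,10R,11E)-4,6,8,10-tetraethyl-6-hydroperoxytetradeca-2,7,11-trienoate F4, along with its allylic isomer. Et2NH in CF3CH2OH closes the ring by peroxy-Michael addition. This fallback gives up stereocontrol at C3 and C6, so 18 must be separated from its ring diastereomers by preparative HPLC before step 13.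

**Step 5 (peroxyketalisation next to a β-lactone).** Lewis-acidic methanol may open the lactone, or a gem-dihydroperoxide may form. The fallback sets out from 6 and returns at 7. Ketone-selective, non-basic methylenation of 6 (Zn, CH2Br2, TiCl4, THF) gives (4R)-4-[(3S)-5-methylideneheptan-3-yl]oxetan-2-one F5. Ozonolysis of F5 in CH2Cl2/MeOH at −78 °C, without reductive work-up, gives 7 under neutral conditions, because the ketone-side carbonyl oxide is trapped by methanol.

Further compounds
F1 | step 6 | methyl (2E,4S)-4-ethyl-6-oxooct-2-enoate | CCC(=O)C[C@H](CC)/C=C/C(=O)OC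
F2 | step 6 | methyl (2E,4S)-4-ethyl-6-hydroperoxy-6-methoxyoct-2-enoate | CCC(OC)(OO)C[C@H](CC)/C=C/C(=O)OC
F3 | step 12 | methyl (2E,4S,7E,10R,11E)-4,6,8,10-tetraethyl-6-hydroxytetradeca-2,7,11-trienoate | CC/C=C/[C@H](CC)C/C(=C/C(O)(CC)C[C@H](CC)/C=C/C(=O)OC)CC
F4 | step 12 | methyl (2E,4S,7E,10R,11E)-4,6,8,10-tetraethyl-6-hydroperoxytetradeca-2,7,11-trienoate | CC/C=C/[C@H](CC)C/C(=C/C(OO)(CC)C[C@H](CC)/C=C/C(=O)OC)CC
F5 | step 5 | (4R)-4-[(3S)-5-methylideneheptan-3-yl]oxetan-2-one | CCC(=C)C[C@H](CC)[C@H]1CC(=O)O1
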